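**Plan**
- Retrosynthesis: the three phenolic MOM ethers come off last; then the C(=O)–CH= bond of the enone on the 2,4-dihydroxyphenyl ring is cut (an aldehyde C–H added across a terminal aryl alkyne); then the Cα=Cβ bond of the other enone (Claisen–Schmidt); then the alkyne goes back to an aryl aldehyde (one-carbon homologation); last the diaryl ether C–O bond para to that aldehyde (SNAr).
- Forward: 2,4,5-trihydroxyacetophenone is MOM-protected at O-4, arylated at O-5 with 4-fluorobenzaldehyde, homologated to the alkyne and condensed with 4-(methoxymethoxy)benzaldehyde to the first chalcone. 2,4-Dihydroxybenzaldehyde, protected only at O-4, is then added across the alkyne to complete the second chalcone chain. No ring is formed.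
- Enabling feature: the free OH at C-2 of the 2,4-dihydroxyphenyl ring is ortho to the ring carbon bearing the enone carbonyl. The matching salicylaldehyde therefore chelates rhodium through this oxygen and hands its formyl carbon (the future C=O) to the terminal alkyne carbon (the future α-CH).
- Stereochemistry: there is no stereocentre. The first E-enone comes from thermodynamically controlled aldol dehydration, the second from syn addition of H and aroyl across the alkyne.

Key step: step 6

Remark: the target has no stereogenic centre, so the only stereochemical task is the E geometry of both enone double bonds.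

**Route**

Step 1
Reactants: 1 1-(2,4,5-trihydroxyphenyl)ethan-1-one
Product: 2 1-[2,5-dihydroxy-4-(methoxymethoxy)phenyl]ethan-1-one
Conditions: MOMCl (1.0 equiv), K2CO3 (1.05 equiv), acetone, 0 °C → rt, Ar
Reagents that add atoms: chloromethyl methyl ether (MOMCl), COCCl
Why: Williamson-type O-alkylation (MOM protection) under acidity control, since one equivalent of carbonate should ionise only the 4-OH, which is para to the acetyl group and the most acidic phenol, while the 2-OH is held in a hydrogen bond to the ketone and the 5-OH is meta to it.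

Step 2
Reactants: 2 1-[2,5-dihydroxy-4-(methoxymethoxy)phenyl]ethan-1-one; 3 4-fluorobenzaldehyde
Product: 4 4-[5-acetyl-4-hydroxy-2-(methoxymethoxy)phenoxy]benzaldehyde
Conditions: 3 (1.1 equiv), K2CO3 (2.5 equiv), degassed DMF, 90 °C, Ar
Reagents that add atoms: none
Why: Nucleophilic aromatic substitution through a Meisenheimer adduct, in which the fluoride of 3 is activated by the para-formyl group and the 5-phenoxide of 2, neither conjugated to nor chelated by the acetyl group, is the stronger and less hindered nucleophile, in line with the known selective 5-O-alkylation of 2,5-dihydroxyacetophenones.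

Step 3
Reactants: 4 4-[5-acetyl-4-hydroxy-2-(methoxymethoxy)phenoxy]benzaldehyde
Product: 5 1-[5-(4-ethynylphenoxy)-2-hydroxy-4-(methoxymethoxy)phenyl]ethan-1-one
Conditions: dimethyl (1-diazo-2-oxopropyl)phosphonate (1.3 equiv), K2CO3 (3 equiv), MeOH, 0 °C → rt
Reagents that add atoms: dimethyl (1-diazo-2-oxopropyl)phosphonate (Ohira–Bestmann reagent), COP(=O)(OC)C(=[N+]=[N-])C(C)=O
Why: Seyferth–Gilbert homologation in its Ohira–Bestmann form, in which the diazomethylphosphonate anion released by methanolysis adds to the aldehyde, eliminates phosphate to a diazoalkene and gives the terminal alkyne after loss of N2 and 1,2-hydride shift, while the far less electrophilic hydrogen-bonded aryl methyl ketone and the MOM ether should be untouched by carbonate in methanol.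

Step 4
Reactants: 5 1-[5-(4-ethynylphenoxy)-2-hydroxy-4-(methoxymethoxy)phenyl]ethan-1-one; 6 4-(methoxymethoxy)benzaldehyde
Product: 8 (E)-1-[5-(4-ethynylphenoxy)-2-hydroxy-4-(methoxymethoxy)phenyl]-3-[4-(methoxymethoxy)phenyl]prop-2-en-1-one, via racemic beta-hydroxy ketone aldol adduct 7 (not isolated)
Conditions: 6 (1.2 equiv), 50% aq KOH, EtOH, rt, Ar; then AcOH to pH 6, 0 °C
Reagents that add atoms: none
Why: Claisen–Schmidt condensation (crossed aldol addition, then E1cB dehydration), in which the methyl ketone of 5 is the only enolisable carbonyl and 6 the only aldehyde, loss of hydroxide from 7 gives the conjugated enone as the thermodynamically favoured E isomer, and the terminal aryl alkyne and MOM ethers are inert to ethanolic KOH at room temperature.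

Step 5
Reactants: 9 2,4-dihydroxybenzaldehyde
Product: 10 2-hydroxy-4-(methoxymethoxy)benzaldehyde
Conditions: MOMCl (1.05 equiv), K2CO3 (1.1 equiv), acetone, 0 °C → rt
Reagents that add atoms: chloromethyl methyl ether (MOMCl), COCCl
Why: Acidity- and hydrogen-bond-controlled MOM protection (Williamson-type O-alkylation), in which the 4-OH para to the formyl group is ionised and alkylated while the 2-OH stays locked in a hydrogen bond to the aldehyde and remains free as the later directing group.

Step 6
Reactants: 8 (E)-1-[5-(4-ethynylphenoxy)-2-hydroxy-4-(methoxymethoxy)phenyl]-3-[4-(methoxymethoxy)phenyl]prop-2-en-1-one; 10 2-hydroxy-4-(methoxymethoxy)benzaldehyde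
Product: 11 (E)-1-[2-hydroxy-4-(methoxymethoxy)phenyl]-3-[4-[4-hydroxy-2-(methoxymethoxy)-5-[(E)-3-[4-(methoxymethoxy)phenyl]prop-2-enoyl]phenoxy]phenyl]prop-2-en-1-one
Conditions: [RhCl(cod)]2 (2.5 mol %), dppf (5 mol %), Na2CO3 (10 mol %), 10 (1.5 equiv), toluene, 100 °C, Ar, slow addition of 8
Reagents that add atoms: none
Why: The phenoxide of 10 binds Rh(I)–dppf through O-2 and places the formyl C–H at the metal; oxidative addition gives a five-membered O,C-chelated aroyl rhodium(III) hydride that is held back from decarbonylation, the terminal alkyne of 8 inserts syn into Rh–H with rhodium at the unsubstituted carbon, and C–C reductive elimination releases the enone and Rh(I). The closest known reaction type is the rhodium-catalysed, chelation-assisted intermolecular hydroacylation of alkynes with salicylaldehydes, which gives 2-alkenoylphenols. No ring is closed and no stereocentre is formed; the only new stereo element is the C=C bond, whose E geometry follows from syn addition of H and aroyl across the triple bond and is also the thermodynamic one. The step needs linear (anti-Markovnikov) regioselectivity, which the steric demand of the dppf-ligated acyl rhodium hydride against the aryl-bearing alkyne carbon should secure, and chemoselectivity for the alkyne over the chalcone C=C of 8, which the much faster insertion of a terminal alkyne than of a 1,2-disubstituted electron-poor alkene should secure. Only 10 has a formyl C–H next to a free phenol, the other phenols are MOM ethers or the ketone-bonded 2'-OH of 8, and slow addition of 8 to excess 10 keeps the alkyne concentration low enough to suppress its rhodium-catalysed dimerisation.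

Step 7
Reactants: 11 (E)-1-[2-hydroxy-4-(methoxymethoxy)phenyl]-3-[4-[4-hydroxy-2-(methoxymethoxy)-5-[(E)-3-[4-(methoxymethoxy)phenyl]prop-2-enoyl]phenoxy]phenyl]prop-2-en-1-one
Product: 12 (E)-1-(2,4-dihydroxyphenyl)-3-[4-[2,4-dihydroxy-5-[(E)-3-(4-hydroxyphenyl)prop-2-enoyl]phenoxy]phenyl]prop-2-en-1-one
Conditions: 3 M aq HCl, MeOH/THF (1:1), 50 °C, Ar, stopped at full conversion
Reagents that add atoms: none
Why: Acid-catalysed cleavage of the three aryl MOM acetals (protonation, loss of the phenol, capture of the methoxymethyl cation by methanol), the standard last step for MOM-protected 2'-hydroxychalcones, in which the diaryl ether and both E-enones should survive dilute HCl and the hydrogen bond from each 2'-OH to its ketone slows oxa-Michael closure to flavanones.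

**Compound list**
1 | 1-(2,4,5-trihydroxyphenyl)ethan-1-one | CC(=O)c1cc(O)c(O)cc1O | starting material
2 | 1-[2,5-dihydroxy-4-(methoxymethoxy)phenyl]ethan-1-one | CC(=O)c1cc(O)c(OCOC)cc1O | intermediate
3 | 4-fluorobenzaldehyde | O=Cc1ccc(F)cc1 | starting material
4 | 4-[5-acetyl-4-hydroxy-2-(methoxymethoxy)phenoxy]benzaldehyde | CC(=O)c1cc(Oc2ccc(C=O)cc2)c(OCOC)cc1O | intermediate
5 | 1-[5-(4-ethynylphenoxy)-2-hydroxy-4-(methoxymethoxy)phenyl]ethan-1-one | CC(=O)c1cc(Oc2ccc(C#C)cc2)c(OCOC)cc1O | intermediate
6 | 4-(methoxymethoxy)benzaldehyde | COCOc1ccc(C=O)cc1 | starting material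
7 | racemic 1-[5-(4-ethynylphenoxy)-2-hydroxy-4-(methoxymethoxy)phenyl]-3-hydroxy-3-[4-(methoxymethoxy)phenyl]propan-1-one | C#Cc1ccc(Oc2cc(C(=O)CC(O)c3ccc(OCOC)cc3)c(O)cc2OCOC)cc1 | intermediate (not isolated)
8 | (E)-1-[5-(4-ethynylphenoxy)-2-hydroxy-4-(methoxymethoxy)phenyl]-3-[4-(methoxymethoxy)phenyl]prop-2-en-1-one | C#Cc1ccc(Oc2cc(C(=O)/C=C/c3ccc(OCOC)cc3)c(O)cc2OCOC)cc1 | intermediate
9 | 2,4-dihydroxybenzaldehyde | O=Cc1ccc(O)cc1O | starting material
10 | 2-hydroxy-4-(methoxymethoxy)benzaldehyde | O=Cc1ccc(OCOC)cc1O | intermediate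
11 | (E)-1-[2-hydroxy-4-(methoxymethoxy)phenyl]-3-[4-[4-hydroxy-2-(methoxymethoxy)-5-[(E)-3-[4-(methoxymethoxy)phenyl]prop-2-enoyl]phenoxy]phenyl]prop-2-en-1-one | O=C(/C=C/c1ccc(Oc2cc(C(=O)/C=C/c3ccc(OCOC)cc3)c(O)cc2OCOC)cc1)c1ccc(OCOC)cc1O | intermediate
12 | (E)-1-(2,4-dihydroxyphenyl)-3-[4-[2,4-dihydroxy-5-[(E)-3-(4-hydroxyphenyl)prop-2-enoyl]phenoxy]phenyl]prop-2-en-1-one | O=C(/C=C/c1ccc(Oc2cc(C(=O)/C=C/c3ccc(O)cc3)c(O)cc2O)cc1)c1ccc(O)cc1O | target

**Step count and risks**

Total steps: 7. Longest linear sequence: 6 (steps 1, 2, 3, 4, 6, 7).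

Steps most likely to fail:

1. Step 6. The alkyne may insert in the opposite sense and deliver the aroyl group to the internal carbon, the terminal alkyne may dimerise on rhodium, or turnover may stall as the chelating 2'-hydroxy ketones bind the metal. The fallback sets out from 4 and builds the same enone by aldol condensation instead. The aldehyde of 4 is masked as its dimethyl acetal (HC(OMe)3, cat. PPTS, MeOH, rt) to give 1-[5-[4-(dimethoxymethyl)phenoxy]-2-hydroxy-4-(methoxymethoxy)phenyl]ethan-1-one F1. Claisen–Schmidt condensation with 6 (KOH, EtOH, rt) should give (E)-1-[5-[4-(dimethoxymethyl)phenoxy]-2-hydroxy-4-(methoxymethoxy)phenyl]-3-[4-(methoxymethoxy)phenyl]prop-2-en-1-one F2. Mild hydrolysis (PPTS, acetone–water, rt), which should spare the aryl MOM ethers, should free 4-[4-hydroxy-2-(methoxymethoxy)-5-[(E)-3-[4-(methoxymethoxy)phenyl]prop-2-enoyl]phenoxy]benzaldehyde F3, which has no enolisable ketone left. Condensation of this aldehyde with 1-[2-hydroxy-4-(methoxymethoxy)phenyl]ethan-1-one F4 (from commercial 2,4-dihydroxyacetophenone with MOMCl, K2CO3, acetone) under KOH/EtOH should give 11, where the route is rejoined.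

2. Step 2. The electron-rich dianion may be oxidised to a quinone on heating, arylation may compete at the 2-oxygen, or the acetyl group may condense with the aldehyde under base. The fallback sets out from 2 and forms the ether by copper catalysis with a partner that carries no carbonyl. Ullmann coupling with 1-bromo-4-iodobenzene (CuI, picolinic acid, K3PO4, DMSO, 80 °C, Ar) should react at the iodide and give 1-[5-(4-bromophenoxy)-2-hydroxy-4-(methoxymethoxy)phenyl]ethan-1-one F5. Sonogashira coupling with trimethylsilylacetylene (PdCl2(PPh3)2, CuI, Et3N, THF, 70 °C) should give 1-[2-hydroxy-4-(methoxymethoxy)-5-[4-[2-(trimethylsilyl)ethynyl]phenoxy]phenyl]ethan-1-one F6. Desilylation (K2CO3, MeOH, rt) should give 5, where the route is rejoined without passing through 4.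

3. Step 1. Site selectivity may be lost, with MOM ether formation at the 5-oxygen or at both catechol oxygens. The fallback sets out from 1 and replaces selective protection by selective unmasking. Exhaustive acetylation (Ac2O, pyridine, cat. DMAP) should give 5-acetylbenzene-1,2,4-triyl triacetate F7. Thiolysis with one equivalent of thiophenol (cat. imidazole, NMP, 0 °C) should remove only the acetate para to the ketone, the best leaving phenoxide, and give 2-acetyl-5-hydroxy-1,4-phenylene diacetate F8. MOM protection of the single free phenol (MOMCl, i-Pr2NEt, CH2Cl2, 0 °C) should give 2-acetyl-5-(methoxymethoxy)-1,4-phenylene diacetate F9. Methanolysis of both acetates (K2CO3, MeOH, rt, Ar) should give 2, where the route is rejoined.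

**Further compounds**
F1 | step 6 | 1-[5-[4-(dimethoxymethyl)phenoxy]-2-hydroxy-4-(methoxymethoxy)phenyl]ethan-1-one | CC(=O)c1cc(Oc2ccc(C(OC)OC)cc2)c(OCOC)cc1O
F2 | step 6 | (E)-1-[5-[4-(dimethoxymethyl)phenoxy]-2-hydroxy-4-(methoxymethoxy)phenyl]-3-[4-(methoxymethoxy)phenyl]prop-2-en-1-one | COC(OC)c1ccc(Oc2cc(C(=O)/C=C/c3ccc(OCOC)cc3)c(O)cc2OCOC)cc1
F3 | step 6 | 4-[4-hydroxy-2-(methoxymethoxy)-5-[(E)-3-[4-(methoxymethoxy)phenyl]prop-2-enoyl]phenoxy]benzaldehyde | O=Cc1ccc(Oc2cc(C(=O)/C=C/c3ccc(OCOC)cc3)c(O)cc2OCOC)cc1
F4 | step 6 | 1-[2-hydroxy-4-(methoxymethoxy)phenyl]ethan-1-one | CC(=O)c1ccc(OCOC)cc1O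
F5 | step 2 | 1-[5-(4-bromophenoxy)-2-hydroxy-4-(methoxymethoxy)phenyl]ethan-1-one | CC(=O)c1cc(Oc2ccc(Br)cc2)c(OCOC)cc1O
F6 | step 2 | 1-[2-hydroxy-4-(methoxymethoxy)-5-[4-[2-(trimethylsilyl)ethynyl]phenoxy]phenyl]ethan-1-one | CC(=O)c1cc(Oc2ccc(C#C[Si](C)(C)C)cc2)c(OCOC)cc1O
F7 | step 1 | 5-acetylbenzene-1,2,4-triyl triacetate | CC(=O)c1cc(OC(C)=O)c(OC(C)=O)cc1OC(C)=O
F8 | step 1 | 2-acetyl-5-hydroxy-1,4-phenylene diacetate | CC(=O)c1cc(OC(C)=O)c(O)cc1OC(C)=O
F9 | step 1 | 2-acetyl-5-(methoxymethoxy)-1,4-phenylene diacetate | CC(=O)c1cc(OC(C)=O)c(OCOC)cc1OC(C)=O
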